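The data are calculated for an exercise, noise included.

**Same start, different end.** Compare the first readings: the south-east run gives a first-order constant of 0.0165 s⁻¹ and the south-west run 0.0147 s⁻¹, although the south-west run holds 7.67 times the c(protic impurity). Yet by 120 s they stand at 75.7% and 32.2%. Freeze that early constant, then.

| setting | south-east | north-west | south-west | delta | beta | theta | epsilon |
|---|---|---|---|---|---|---|---|
| starting material | 1 M | 1 M | 1 M | 1.0 M | 1.0 M | 1.0 M | 1.0 M |
| reagent | 0.95 M | 0.95 M | 0.95 M | 0.950 M | 0.950 M | 0.950 M | 0.950 M |
| protic impurity | 0.30 M | 0.68 M | 2.3 M | 0.250 M | 0.500 M | 1.00 M | 2.00 M |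
| initiator | 20 mM | 20 mM | 20 mM | 20 mM | 20 mM | 20 mM | 20 mM |
| remark | run made earlier | run made earlier | run made earlier |  |  |  |  |
| time |  |  |  | 2.0 min | 2.0 min | 2.0 min | 2.0 min |

| south-east: time / s | south-east: product / % | north-west: time / s | north-west: product / % | south-west: time / s | south-west: product / % |
|---|---|---|---|---|---|
| 15.0 | 24.8 | 15.0 | 23.9 | 10.0 | 14.7 |
| 40.0 | 49.2 | 40.0 | 44.8 | 20.0 | 22.2 |
| 80.0 | 68.4 | 80.0 | 58.0 | 50.0 | 30.1 |
| 120 | 75.7 | 120 | 61.8 | 120 | 32.2 |

(standard deviation of a reading: 0.3 percentage points)

1. amount of product at the end, in percent of the starting material charged for delta, beta, theta, epsilon, in this order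
2. the shape of the row from first to last (hardly changes / rises, then falls / falls all the way / rises all the way / falls, then rises)

**Main step.** With one reagent per product and nothing else at work, the charge allows 95.0%, so in this first picture reagent is the limiting reagent.

**Add the quench.** My own reading is a race: assume the protic impurity consumes starting material too, one for one, and that both paths are pseudo-first-order in starting material. Product gained per starting material quenched is then h/c(protic impurity), where h is the break-even impurity 0.922 M, the c(protic impurity) at which both paths run equally fast. Integrated, product = h ln(charged c(protic impurity)/remaining c(protic impurity)). I took h from the south-west run, treating it as finished and counting its missing starting material as quenched.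

For epsilon, product and quench must add up to the charge. Two passes from the south-west value give 38.2% and 34.1%, so take their mean, 36.1%.

**Add the clock.** In delta, the two frozen paths together leave 8.03% of the starting material at 2.0 min. Expect a falling row, with delta somewhat below its plateau.

**The forecast.** It reads 78%, 67.5%, 53% and 35.5%, shape falls all the way, on the ground that “the impurity does not slow the reaction at the start; it cuts it off early”. The forecast has the active species killed in proportion to impurity, where my reckoning races the starting material.

**The flask.** It gives 77.7%, 68.1%, 53.2% and 35.5%, shape falls all the way. Delta still holds 7.4% starting material.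

    initiator → 2 initiating radical (k = 0.00374 s⁻¹)
    starting material + initiating radical → capped initiator + first chain carrier (k = 7.63 × 10⁵ M⁻¹ s⁻¹)
    reagent + first chain carrier ⇌ product + second chain carrier (K = 2.88, k = 1.07 × 10⁵ M⁻¹ s⁻¹)
    starting material + second chain carrier → by-product + first chain carrier (k = 30600 M⁻¹ s⁻¹)
    2 first chain carrier → ended chains A (k = 2.50 × 10⁶ M⁻¹ s⁻¹)
    2 second chain carrier → ended chains B (k = 1.70 × 10⁸ M⁻¹ s⁻¹)
    starting material + protic impurity → quenched substrate (k = 0.0224 M⁻¹ s⁻¹)

**Race read.** Epsilon keeps 68% of its protic impurity, and h turns that into 35.9% against 35.5%. Theta keeps 55%, which gives 55.4% against 53.2%. In epsilon, the reaction of starting material with protic impurity to quenched substrate and the reaction of second chain carrier to ended chains B act together: epsilon gives 35.5% product as run, 88.5% without the first of these reactions, and 83.1% without the second.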